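The data were computed with made-up constants, noise included.

common to all: starting material 0.37 M; capture agent 0.0185 M

| run | activator | remark | time |
|---|---|---|---|
| eta | 1 M | run made earlier |  |
| theta | 2.7 M | run made earlier |  |
| Saturday's | 0.740 M |  | 10 min |
| Sunday's | 2.20 M |  | 10 min |

| eta: time / min | eta: ring / % | theta: time / min | theta: ring / % |
|---|---|---|---|
| 0.500 | 1.8 | 0.667 | 3.8 |
| 1.00 | 3.0 | 2.00 | 11.4 |
| 2.00 | 5.5 | 3.00 | 17.2 |
| 4.00 | 15.4 | 5.00 | 30.2 |
| 8.00 | 25.5 | 8.00 | 42.6 |

(standard deviation of a reading: 1 percentage point)

* which of the two there is more of at the end, counted by the starting material in each, Saturday's (ring / side product)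
* which of the two there is more of at the end, counted by the starting material in each, Sunday's (ring / side product)
* ring at the end, in percent of the starting material charged, Saturday's
* ring at the end, in percent of the starting material charged, Sunday's

- percent here means starting material units held: one open dimer or side product counts as two
- steps thought possible: starting material + activated form -> open dimer; starting material + activator -> activated form; activator -> decomposition product; starting material + activated form -> side product; capture agent + activated form -> trapped intermediate; activated form -> ring

- The eta run, with 1 M of activator, holds 25.5% ring at 8.00 min; the theta run, with 2.7 M, holds 42.6% at the same time. In logarithms this gives 0.517: the apparent order in c(activator), the logarithm of the ring ratio at equal time divided by the logarithm of the activator ratio. It is a reading, with the scatter of its two readings.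
- Bound from below: scaled by that power, we reckon Sunday's at 38.3% ring at 8.00 min and Saturday's at 21.8%, though Saturday's lies outside the two charges. No listed step consumes ring, so we take these reckoned values as floors at 10 min too.
- Bound from above: a straight line through the origin stretches them to 47.9% and 27.2%. But the last two theta readings give a time power of 0.732, below the straight line's one. Tightened with that reading, which carries the scatter too, our reckoned ceilings are 45.1% for Sunday's and 25.7% for Saturday's.
- The forecast says 23% for Saturday's, inside our bracket, and 46% for Sunday's, above the tightened ceiling by 0.90 percentage points against a scatter of 1 point. It calls ring on Saturday's and ring on Sunday's, and says: “Side product was never measured”. We bracket no side product.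
- Saturday's flask gives 23.1% ring and Sunday's 43.1%, both inside our brackets. Side product holds 41.9% on Saturday's, where the forecast's call fails, and 29.4% on Sunday's, where it stands. Saturday's against Sunday's gives an order of 0.572. Carried from Sunday's with 0.517, the neighbour flask with 0.55 M of activator comes to 21.1%; it holds 18.2%.

    starting material + activated form → open dimer (k = 0.590 M⁻¹ min⁻¹)
    starting material + activator → activated form (k = 0.340 M⁻¹ min⁻¹)
    activator → decomposition product (k = 1.20 × 10⁻⁴ min⁻¹)
    starting material + activated form → side product (k = 1.30 M⁻¹ min⁻¹)
    capture agent + activated form → trapped intermediate (k = 0.160 M⁻¹ min⁻¹)
    activated form → ring (k = 0.160 min⁻¹)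

- On Sunday's, the step to side product ran while starting material, the limiting reagent, lasted: it had 79% of its turnover behind it at 2.00 min, and starting material was down to 1.09% at 5.00 min. The closure to ring, with 23% behind it at 2.00 min, went on from the activated form, which still held 13.3% of the charge at 10.0 min.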